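## Structural features

The target is a 3,5-dihydro-2H-benzofuran-6-one: a 2,4-cyclohexadienone ring (C3a, C4, C5, C6, C7, C7a) fused along C3a–C7a to a dihydrofuran ring (O1, C2, C3). C2 (3,4,5-trimethoxyphenyl) and C3 (methyl) are adjacent stereocentres, trans, both S. The third stereocentre, C5 (R), is quaternary, carries allyl and methoxy, and is separated from C3 by the sp2 atoms C3a and C4, with the allyl group on the face of the aryl group. C6=O lies between C5 and the vinylogous ester C7(OMe)=C7a–O1, so the six-membered ring is an ortho-quinol ether that cannot aromatise. Fragile points are the C5-allyl/dienone pair ([3,3] shift of allyl to C3a, light-induced ring opening), the vinylogous ester (alkoxide exchange at C7a), the electron-rich benzylic C2–O1 bond (ionisation) and the terminal alkene. The real difficulty is C5: a fully substituted, oxygenated sp3 carbon in a ring otherwise at phenol oxidation level, remote from the C2/C3 stereo elements. The key step exploits the fact that C6, C3a, C4 and C5 map onto a 4,4-disubstituted cyclobutenone and C7/C7a onto an alkoxyalkyne whose oxygen is O1, so the dienone and the dihydrofuran can be assembled without ever passing through an arene.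

## Logic of the disconnections

24 is taken back to 23 and then to 22 by cutting the C7–OMe bond. The C7 oxygen cannot ride on the alkyne (a 1,2-dialkoxyalkyne is not a usable partner), and C7 is the one nucleophilic carbon of 22. The gain is that 22 is the direct product of the ring-forming cascade. The forward demand is site-selective halogenation beside an allyl group and an electron-rich arene, and a C–O coupling mild enough not to open the vinylogous ester or move the allyl group.

22 is opened to 18 through 21, 20 and 19 by cutting C5–C6, C6–C7 and C3a–C7a. This removes both rings and the quaternary stereocentre in one operation and leaves a monocyclic four-membered ketone with a tethered alkyne. The forward step must be triggered cold, must find the alkyne before the ketene is lost, and has only the C3 methyl group to steer the face at C5.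

18 is taken back through 17 and 15 to 14 by functional-group changes only: C6 ketone to carbinol, terminal alkyne to dichlorovinyl ether, carbinol back to ketone. The reason is that the alkyne can only be released with butyllithium, which no ketone survives. The gain is that the alkyne is carried in a robust latent form through five steps. The demand is a neutral, cold reoxidation in the presence of an acid- and heat-sensitive alkynyl ether.

14 is taken back through 13 and 12 to 11 by cutting the C5–OMe and C5–allyl bonds and returning C6=O to a CCl2 group. While C6 is still CCl2, the ring has a single carbonyl (future C5), so the allyl nucleophile has only one site to attack. A cyclobutenedione was avoided because it would leave that regiochemistry open. The demand is a hydrolysis of the gem-dichloride that does not trigger a 1,2-shift from C5.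

11 is cut to 8 and 10 (from 9) at C3a–C6 and C4–C5. A ketene adds to a terminal alkyne with its carbonyl carbon on the terminal carbon, which places the latent C6 next to C3a as required. The gain is a four-membered ring from an alkyne in one step. The demand is chemoselectivity for the alkyne over the dichlorovinyl ether and the arene.

8 is cut to 5 and 7 (from 6) at O1–C7a. The hydroxyl is masked for the ketene step and at the same time receives the two carbons that become C7a and C7. The demand is clean alkoxide formation beside a terminal alkyne.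

5 is cut to 3 and 4 (from 2, from 1) at C2–C3. Both stereocentres and their anti relationship arise in one step from commercial material. The (R) configuration of 1 is required because the carbon–carbon bond forms with net inversion at the methyl-bearing carbon. The demand is good anti selectivity with an aromatic aldehyde.

## Other disconnections considered

Alternative 1: The cut is O1–C2, made on a fully aromatic diarylpropane.
- Forward step: phenol A1, whose C3 centre would come from an asymmetric alkene hydrogenation, would be oxidised with Ag2O at its 4-alkyl-2,6-dimethoxyphenol ring to the para-quinone methide A2. The hydroxyl of the other ring would add to the methide carbon and close the dihydrofuran of A3, trans at C2/C3 because the aryl group avoids the C3 methyl.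
- In favour: the closure is a well-known, biomimetic reaction class, every isolated intermediate is a robust arene, and the absolute configuration comes from a catalytic step. On mechanistic security this is the better plan; on C2/C3 control it is the equal of the chosen one.
- Against: A2 needs a free 4-hydroxyl, so the trimethoxyphenyl ring must be completed afterwards. A3 still has an aromatic ring with nothing at C5, so allyl, C5-methoxy and the dienone all come after the key step (deprotection, O-allylation, Claisen shift to C5, oxidative methoxylation). The last of these must choose C5 over C7 and C3a and gets no more facial guidance than the chosen cascade.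
- Comparison: on structure, the chosen plan builds the quaternary carbon inside the ring-forming event, while this one postpones it. On step economy the two should be close, this one somewhat longer once the end game is counted.

Alternative 2: The cut is O1–C7a.
- Forward step: catechol A4, with the C2/C3 pair already in its side chain, would be oxidised (o-chloranil or Ag2O) to its ortho-quinone A5. The secondary hydroxyl would add 5-exo to C7a, and re-oxidation would give the bicyclic ortho-quinone A6.
- In favour: A6 has the oxidation level of the target and the C7 methoxy from the start. Only allyl addition at the C5 carbonyl (the C6 carbonyl is part of a vinylogous ester and less electrophilic) and O-methylation at C5 would remain. In step economy this is the better plan, and it needs no halogenation/etherification at C7. It also allows reagent control at C5 with a chiral allyl donor, which the chosen cascade cannot offer.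
- Against: A5 is electron-rich and has a benzylic hydrogen at C3, so it could tautomerise at the quinone stage, which would erase C3. The hydroxyl can reach C4 as well as C7a, and the C7 methoxy donor lowers the electrophilicity of C7a. The benzylic carbinol and the aryl ring must survive two oxidations.
- Comparison: on mechanism neither plan is secure, this one for regiochemistry and stability, the chosen one for an untested intramolecular cycloaddition. The chosen plan fixes every carbon by construction, which is why it was preferred.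

Alternative 3: The cut is C3–C3a, restored by ring contraction.
- Forward step: diazoketone A7, an enantiopure 3-diazoflavanone, would lose N2 on irradiation in methanol. The aryl carbon C3a would migrate to C3 (Wolff rearrangement) and methanol would add to the former carbonyl carbon, giving ester A8, trans because the ester-bearing carbon can equilibrate.
- In favour: photo-Wolff ring contraction is established chemistry, so on mechanism this is the more secure plan. The allyl group is already on the C6 oxygen for a Claisen shift to C5. The thermodynamic trans outcome is at least the equal of the anti-selective propargylation used here.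
- Against: C3 arrives as a carboxylate and needs about three operations to become methyl. The C2 centre of A7 can be lost by base-induced retro-oxa-Michael ring opening during diazo transfer. As in Alternative 1, C5 is left to a late oxidative methoxylation with the same regiochemical and facial uncertainties.
- Comparison: this should be the longest of the four plans. Its key step forms a bond (C3–C3a) that the chosen plan takes from commercial material, whereas the chosen cascade forms both rings and the quaternary carbon.

Key step: step 11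

Assumption: benzofuranone numbering (O1, C2, C3, C3a, C4, C5, C6, C7, C7a) is used for the matching atoms of all intermediates, and the four-ring carbon that becomes C5 is carried as both epimers because it turns planar in ketene 19.

## Route

**Step 1**

Reactants: 1 (R)-but-3-yn-2-ol

Product: 2 (R)-but-3-yn-2-yl methanesulfonate

Conditions: MsCl, Et3N, CH2Cl2, −78 to 0 °C

Reagents that add atoms: methanesulfonyl chloride `CS(=O)(=O)Cl`

Why: O-sulfonylation of a secondary propargylic alcohol; no bond to the stereocentre is broken, so the (R) configuration is retained.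

**Step 2**

Reactants: 2 (R)-but-3-yn-2-yl methanesulfonate; 3 3,4,5-trimethoxybenzaldehyde

Product: 5 (1S,2S)-2-methyl-1-(3,4,5-trimethoxyphenyl)but-3-yn-1-ol, via allenylindium reagent 4 (not isolated)

Conditions: Pd(dppf)Cl2 (5 mol %), InI, THF–DMPU (3:1), 20 °C; aq. NH4Cl

Reagents that add atoms: none

Why: Marshall propargylation: zerovalent palladium, formed from the precatalyst by InI, displaces the mesylate anti in SN2′ fashion and passes the allenyl group to indium, and allenylindium 4 adds to the aldehyde through a cyclic SE2′ transition state. Aryl and methyl avoid each other in that transition state, which sets C2 and C3 anti, and the net inversion at the methyl-bearing carbon turns (R)-2 into the (S) centre, so the (1S,2S) alcohol is expected; any syn isomer is to be removed by chromatography.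

**Step 3**

Reactants: 5 (1S,2S)-2-methyl-1-(3,4,5-trimethoxyphenyl)but-3-yn-1-ol; 6 trichloroethylene

Product: 8 5-[(1S,2S)-1-{[(E)-1,2-dichloroethenyl]oxy}-2-methylbut-3-yn-1-yl]-1,2,3-trimethoxybenzene, via dichloroacetylene 7 (not isolated)

Conditions: KH (1.05 equiv), THF, 0 °C; then 6, −50 to 20 °C

Reagents that add atoms: none

Why: Dichlorovinyl ether synthesis from trichloroethylene: the potassium alkoxide dehydrochlorinates 6 to dichloroacetylene 7, which stays in solution and is consumed at once by anti addition of the alkoxide, giving the E ether. The group protects the hydroxyl for the ketene step and already holds the carbons that become C7a and C7; one equivalent of base is used so that the alkyne C–H is left alone.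

**Step 4**

Reactants: 8 5-[(1S,2S)-1-{[(E)-1,2-dichloroethenyl]oxy}-2-methylbut-3-yn-1-yl]-1,2,3-trimethoxybenzene; 9 trichloroacetyl chloride

Product: 11 4,4-dichloro-3-[(1S,2S)-1-{[(E)-1,2-dichloroethenyl]oxy}-1-(3,4,5-trimethoxyphenyl)propan-2-yl]cyclobut-2-en-1-one, via dichloroketene 10 (not isolated)

Conditions: Zn–Cu couple, Et2O–DME, slow addition of 9, 20–35 °C

Reagents that add atoms: none

Why: Dichloroketene–alkyne [2+2] cycloaddition; the ketene carbonyl carbon bonds to the terminal alkyne carbon, so the CCl2 group (latent C6) ends next to the substituted carbon (C3a). The dichlorovinyl ether is a hindered, electron-poor alkene and should not compete, and DME binds ZnCl2 away from the benzylic ether; 11 is used without delay to avoid a 1,3-chlorine shift.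

**Step 5**

Reactants: 11 4,4-dichloro-3-[(1S,2S)-1-{[(E)-1,2-dichloroethenyl]oxy}-1-(3,4,5-trimethoxyphenyl)propan-2-yl]cyclobut-2-en-1-one

Product: 12 4,4-dichloro-3-[(1S,2S)-1-{[(E)-1,2-dichloroethenyl]oxy}-1-(3,4,5-trimethoxyphenyl)propan-2-yl]-1-(prop-2-en-1-yl)cyclobut-2-en-1-ol (both epimers at C1 of the ring)

Conditions: CH2=CHCH2MgBr, THF, −78 °C; aq. NH4Cl at −78 °C

Reagents that add atoms: allylmagnesium bromide `C=CC[Mg]Br`

Why: 1,2-Addition of an allyl Grignard reagent to the only carbonyl group, which is the future C5; because C6 is still a CCl2 group there is no second carbonyl to compete. The configuration of the new carbinol is irrelevant, since this carbon becomes sp2 in step 11; cold quench prevents rearrangement of the chlorinated alkoxide.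

**Step 6**

Reactants: 12 4,4-dichloro-3-[(1S,2S)-1-{[(E)-1,2-dichloroethenyl]oxy}-1-(3,4,5-trimethoxyphenyl)propan-2-yl]-1-(prop-2-en-1-yl)cyclobut-2-en-1-ol

Product: 13 5-[(1S,2S)-2-[4,4-dichloro-3-methoxy-3-(prop-2-en-1-yl)cyclobut-1-en-1-yl]-1-{[(E)-1,2-dichloroethenyl]oxy}propyl]-1,2,3-trimethoxybenzene (both epimers at the methoxy-bearing ring carbon)

Conditions: Me3OBF4, 1,8-bis(dimethylamino)naphthalene, 4 Å MS, CH2Cl2, 0 to 20 °C

Reagents that add atoms: trimethyloxonium tetrafluoroborate `C[O+](C)C.F[B-](F)(F)F`

Why: O-Methylation of a hindered tertiary alcohol with a Meerwein salt and a non-nucleophilic amine; no alkoxide is formed, so the neighbouring CCl2 group cannot be displaced or trigger a ring contraction.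

**Step 7**

Reactants: 13 5-[(1S,2S)-2-[4,4-dichloro-3-methoxy-3-(prop-2-en-1-yl)cyclobut-1-en-1-yl]-1-{[(E)-1,2-dichloroethenyl]oxy}propyl]-1,2,3-trimethoxybenzene

Product: 14 2-[(1S,2S)-1-{[(E)-1,2-dichloroethenyl]oxy}-1-(3,4,5-trimethoxyphenyl)propan-2-yl]-4-methoxy-4-(prop-2-en-1-yl)cyclobut-2-en-1-one (both epimers at C4 of the ring)

Conditions: AgNO3, CaCO3, acetone–H2O (4:1), 0 to 20 °C, dark

Reagents that add atoms: water `O`

Why: Silver-assisted hydrolysis of an allylic gem-dichloride: loss of chloride gives a chlorine-stabilised cyclobutenyl cation, water adds at the chlorinated carbon and HCl is lost, so the C6 carbonyl appears next to C3a. CaCO3 keeps the medium near neutral for the benzylic ether and the dichlorovinyl ether.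

**Step 8**

Reactants: 14 2-[(1S,2S)-1-{[(E)-1,2-dichloroethenyl]oxy}-1-(3,4,5-trimethoxyphenyl)propan-2-yl]-4-methoxy-4-(prop-2-en-1-yl)cyclobut-2-en-1-one

Product: 15 2-[(1S,2S)-1-{[(E)-1,2-dichloroethenyl]oxy}-1-(3,4,5-trimethoxyphenyl)propan-2-yl]-4-methoxy-4-(prop-2-en-1-yl)cyclobut-2-en-1-ol (mixture of ring diastereomers)

Conditions: NaBH4, CeCl3·7H2O, MeOH, −40 °C

Reagents that add atoms: none

Why: Luche reduction gives clean 1,2-reduction of the enone; the ketone is parked as a carbinol because the next step needs butyllithium. All diastereomers are used, since this centre is reoxidised in step 10.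

**Step 9**

Reactants: 15 2-[(1S,2S)-1-{[(E)-1,2-dichloroethenyl]oxy}-1-(3,4,5-trimethoxyphenyl)propan-2-yl]-4-methoxy-4-(prop-2-en-1-yl)cyclobut-2-en-1-ol

Product: 17 2-[(1S,2S)-1-(ethynyloxy)-1-(3,4,5-trimethoxyphenyl)propan-2-yl]-4-methoxy-4-(prop-2-en-1-yl)cyclobut-2-en-1-ol, via chloroethynyl ether 16 (not isolated)

Conditions: n-BuLi (3.3 equiv), THF, −78 to −40 °C; MeOH, −78 °C; pH 7 buffer

Reagents that add atoms: none

Why: Conversion of a 1,2-dichlorovinyl ether into an ynol ether: one equivalent of base forms the lithium alkoxide, the second removes the vinyl proton and LiCl is lost to give chloroalkyne 16, and the third exchanges chlorine for lithium; protonation gives the terminal alkynyl ether. Everything else in 15 (ethers, alkenes, alkoxide) is inert to n-BuLi at this temperature.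

**Step 10**

Reactants: 17 2-[(1S,2S)-1-(ethynyloxy)-1-(3,4,5-trimethoxyphenyl)propan-2-yl]-4-methoxy-4-(prop-2-en-1-yl)cyclobut-2-en-1-ol

Product: 18 2-[(1S,2S)-1-(ethynyloxy)-1-(3,4,5-trimethoxyphenyl)propan-2-yl]-4-methoxy-4-(prop-2-en-1-yl)cyclobut-2-en-1-one (both epimers at C4 of the ring)

Conditions: MnO2 (activated, excess), CH2Cl2, 0 to 20 °C; filter, concentrate cold, use at once

Reagents that add atoms: none

Why: MnO2 oxidation of an allylic (cyclobutenyl) alcohol under neutral, heterogeneous conditions that an acid-sensitive ynol ether should tolerate. The product is kept at or below 20 °C because benzylic alkynyl ethers rearrange on warming.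

**Step 11**

Reactants: 18 2-[(1S,2S)-1-(ethynyloxy)-1-(3,4,5-trimethoxyphenyl)propan-2-yl]-4-methoxy-4-(prop-2-en-1-yl)cyclobut-2-en-1-one

Product: 22 (2S,3S,5R)-5-methoxy-3-methyl-5-(prop-2-en-1-yl)-2-(3,4,5-trimethoxyphenyl)-3,5-dihydro-1-benzofuran-6(2H)-one, via vinylketene 19 (not isolated), via bicyclic cyclobutenone 20 (not isolated), via dienylketene 21 (not isolated)

Conditions: hν (350 nm, Pyrex), degassed toluene (0.005 M), 0–10 °C; then dark, 25–40 °C; chromatography

Reagents that add atoms: none

Why: Proposed new method: light-induced 4-electron opening of cyclobutenone 18 gives vinylketene 19, whose electrophilic carbon C6 is attacked by the nucleophilic terminal carbon C7 of the ynol ether while C3a closes onto the oxygen-stabilised C7a, an intramolecular ketene–alkyne [2+2] event that gives the strained bicyclic cyclobutenone 20; 20 reopens by a second 4-electron process to dienylketene 21, which closes by thermal disrotatory 6-electron electrocyclisation between C5 and C6 to dienone 22. The closest known reaction type is the Danheiser benzannulation of cyclobutenones with alkoxyalkynes, here made intramolecular and, because C5 is quaternary, expected to stop at the 2,4-dienone instead of tautomerising to a phenol. The dihydrofuran ring closes in the cycloaddition by C3a–C7a bond formation across the three-atom tether C3–C2–O1, a 5-exo-dig mode at the alkyne; the six-membered ring closes in the electrocyclisation, for which the cis placement of C4 and C7 about C3a=C7a is enforced by the five-membered ring. The regiochemistry (C6 to C7, C3a to C7a) is secured twice, by the polarisation of the ynol ether and by the tether, which cannot reach the other orientation. C5 is the only new stereocentre; it is set in the disrotatory closure, where the helical sense of 21 is biased only by the C3 methyl group through its contact with C4–H, so modest selectivity is expected, and the minor (5S) epimer F8 is to be removed by chromatography and can be irradiated again, since light reopens either dienone to the same ketene 21. Light at 0–10 °C is chosen over heating because the benzylic alkynyl ether of 18 is liable to a [3,3] shift onto the arene and to retro-ene loss of ketene below the temperature a thermal cyclobutenone opening needs, and because 22 can suffer a [3,3] allyl shift to C3a when heated; high dilution suppresses ketene dimerisation.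

**Step 12**

Reactants: 22 (2S,3S,5R)-5-methoxy-3-methyl-5-(prop-2-en-1-yl)-2-(3,4,5-trimethoxyphenyl)-3,5-dihydro-1-benzofuran-6(2H)-one

Product: 23 (2S,3S,5R)-7-bromo-5-methoxy-3-methyl-5-(prop-2-en-1-yl)-2-(3,4,5-trimethoxyphenyl)-3,5-dihydro-1-benzofuran-6(2H)-one

Conditions: NBS, CH2Cl2, −40 to 0 °C, dark

Reagents that add atoms: N-bromosuccinimide `O=C1CCC(=O)N1Br`

Why: Electrophilic bromination at C7, the α-carbon of the vinylogous ester and the most nucleophilic carbon of 22; the oxocarbenium ion at C7a then loses the C7 proton. Low temperature and darkness keep ionic bromination away from the trimethoxyphenyl ring and radical bromination away from the allyl group.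

**Step 13**

Reactants: 23 (2S,3S,5R)-7-bromo-5-methoxy-3-methyl-5-(prop-2-en-1-yl)-2-(3,4,5-trimethoxyphenyl)-3,5-dihydro-1-benzofuran-6(2H)-one

Product: 24 (2S,3S,5R)-5,7-dimethoxy-3-methyl-5-(prop-2-en-1-yl)-2-(3,4,5-trimethoxyphenyl)-3,5-dihydro-1-benzofuran-6(2H)-one

Conditions: CuI (20 mol %), 3,4,7,8-tetramethyl-1,10-phenanthroline (40 mol %), Cs2CO3, MeOH (10 equiv), toluene, 80 °C

Reagents that add atoms: methanol `CO`

Why: Ullmann-type C–O coupling of an activated alkenyl bromide (α-bromo enone) with methanol under monovalent copper catalysis; the carbonate base keeps free methoxide low, which protects the vinylogous ester at C7a. No stereocentre is touched: C5 is quaternary and C2/C3 are not acidic under these conditions.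

## Compound list

```
1 | (R)-but-3-yn-2-ol | C[C@@H](O)C#C | starting material
2 | (R)-but-3-yn-2-yl methanesulfonate | C[C@@H](OS(C)(=O)=O)C#C | intermediate
3 | 3,4,5-trimethoxybenzaldehyde | COc1cc(C=O)cc(OC)c1OC | starting material
4 | (P)-buta-1,2-dien-1-yl(iodo)indium methanesulfonate, trivalent indium (not isolated) | CS(=O)(=O)O[In](I)C([H])=[C@@]=C([H])C | intermediate
5 | (1S,2S)-2-methyl-1-(3,4,5-trimethoxyphenyl)but-3-yn-1-ol | C#C[C@H](C)[C@H](O)c1cc(OC)c(OC)c(OC)c1 | intermediate
6 | trichloroethylene | ClC=C(Cl)Cl | starting material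
7 | dichloroacetylene (not isolated) | ClC#CCl | intermediate
8 | 5-[(1S,2S)-1-{[(E)-1,2-dichloroethenyl]oxy}-2-methylbut-3-yn-1-yl]-1,2,3-trimethoxybenzene | C#C[C@H](C)[C@H](O/C(Cl)=C\Cl)c1cc(OC)c(OC)c(OC)c1 | intermediate
9 | trichloroacetyl chloride | ClC(=O)C(Cl)(Cl)Cl | starting material
10 | dichloroketene (not isolated) | ClC(Cl)=C=O | intermediate
11 | 4,4-dichloro-3-[(1S,2S)-1-{[(E)-1,2-dichloroethenyl]oxy}-1-(3,4,5-trimethoxyphenyl)propan-2-yl]cyclobut-2-en-1-one | O=C1C=C(C1(Cl)Cl)[C@H](C)[C@H](O/C(Cl)=C\Cl)c1cc(OC)c(OC)c(OC)c1 | intermediate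
12 | 4,4-dichloro-3-[(1S,2S)-1-{[(E)-1,2-dichloroethenyl]oxy}-1-(3,4,5-trimethoxyphenyl)propan-2-yl]-1-(prop-2-en-1-yl)cyclobut-2-en-1-ol (both ring epimers) | C=CCC1(O)C=C(C1(Cl)Cl)[C@H](C)[C@H](O/C(Cl)=C\Cl)c1cc(OC)c(OC)c(OC)c1 | intermediate
13 | 5-[(1S,2S)-2-[4,4-dichloro-3-methoxy-3-(prop-2-en-1-yl)cyclobut-1-en-1-yl]-1-{[(E)-1,2-dichloroethenyl]oxy}propyl]-1,2,3-trimethoxybenzene (both ring epimers) | C=CCC1(OC)C=C(C1(Cl)Cl)[C@H](C)[C@H](O/C(Cl)=C\Cl)c1cc(OC)c(OC)c(OC)c1 | intermediate
14 | 2-[(1S,2S)-1-{[(E)-1,2-dichloroethenyl]oxy}-1-(3,4,5-trimethoxyphenyl)propan-2-yl]-4-methoxy-4-(prop-2-en-1-yl)cyclobut-2-en-1-one (both ring epimers) | C=CCC1(OC)C=C(C1=O)[C@H](C)[C@H](O/C(Cl)=C\Cl)c1cc(OC)c(OC)c(OC)c1 | intermediate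
15 | 2-[(1S,2S)-1-{[(E)-1,2-dichloroethenyl]oxy}-1-(3,4,5-trimethoxyphenyl)propan-2-yl]-4-methoxy-4-(prop-2-en-1-yl)cyclobut-2-en-1-ol (ring diastereomers) | C=CCC1(OC)C=C(C1O)[C@H](C)[C@H](O/C(Cl)=C\Cl)c1cc(OC)c(OC)c(OC)c1 | intermediate
16 | lithium 2-[(1S,2S)-1-[(chloroethynyl)oxy]-1-(3,4,5-trimethoxyphenyl)propan-2-yl]-4-methoxy-4-(prop-2-en-1-yl)cyclobut-2-en-1-olate (not isolated) | C=CCC1(OC)C=C(C1[O-])[C@H](C)[C@H](OC#CCl)c1cc(OC)c(OC)c(OC)c1.[Li+] | intermediate
17 | 2-[(1S,2S)-1-(ethynyloxy)-1-(3,4,5-trimethoxyphenyl)propan-2-yl]-4-methoxy-4-(prop-2-en-1-yl)cyclobut-2-en-1-ol (ring diastereomers) | C=CCC1(OC)C=C(C1O)[C@H](C)[C@H](OC#C)c1cc(OC)c(OC)c(OC)c1 | intermediate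
18 | 2-[(1S,2S)-1-(ethynyloxy)-1-(3,4,5-trimethoxyphenyl)propan-2-yl]-4-methoxy-4-(prop-2-en-1-yl)cyclobut-2-en-1-one (both ring epimers) | C=CCC1(OC)C=C(C1=O)[C@H](C)[C@H](OC#C)c1cc(OC)c(OC)c(OC)c1 | intermediate
19 | 2-[(1S,2S)-1-(ethynyloxy)-1-(3,4,5-trimethoxyphenyl)propan-2-yl]-4-methoxyhepta-1,3,6-trien-1-one (vinylketene, C3=C4 geometry open, not isolated) | O=C=C(C=C(OC)CC=C)[C@H](C)[C@H](OC#C)c1cc(OC)c(OC)c(OC)c1 | intermediate
20 | (3S,4S)-5-(2-methoxypenta-1,4-dien-1-yl)-4-methyl-3-(3,4,5-trimethoxyphenyl)-2-oxabicyclo[3.2.0]hept-1(7)-en-6-one (C5 configuration open, not isolated) | O=C1C=C2O[C@H](c3cc(OC)c(OC)c(OC)c3)[C@@H](C)C12C=C(OC)CC=C | intermediate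
21 | 2-[(4S,5S)-3-(2-methoxypenta-1,4-dien-1-yl)-4-methyl-5-(3,4,5-trimethoxyphenyl)-4,5-dihydrofuran-2-yl]ethen-1-one (dienylketene, not isolated) | O=C=CC1=C(C=C(OC)CC=C)[C@H](C)[C@@H](c2cc(OC)c(OC)c(OC)c2)O1 | intermediate
22 | (2S,3S,5R)-5-methoxy-3-methyl-5-(prop-2-en-1-yl)-2-(3,4,5-trimethoxyphenyl)-3,5-dihydro-1-benzofuran-6(2H)-one | C=CC[C@@]1(OC)C=C2C(=CC1=O)O[C@H](c1cc(OC)c(OC)c(OC)c1)[C@H]2C | intermediate
23 | (2S,3S,5R)-7-bromo-5-methoxy-3-methyl-5-(prop-2-en-1-yl)-2-(3,4,5-trimethoxyphenyl)-3,5-dihydro-1-benzofuran-6(2H)-one | C=CC[C@@]1(OC)C=C2C(=C(Br)C1=O)O[C@H](c1cc(OC)c(OC)c(OC)c1)[C@H]2C | intermediate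
24 | (2S,3S,5R)-5,7-dimethoxy-3-methyl-5-(prop-2-en-1-yl)-2-(3,4,5-trimethoxyphenyl)-3,5-dihydro-1-benzofuran-6(2H)-one | C=CC[C@@]1(OC)C=C2C(=C(OC)C1=O)O[C@H](c1cc(OC)c(OC)c(OC)c1)[C@H]2C | target
```

## Step count and least certain steps

Total: 13 steps. Longest linear sequence: 13 steps (1 to 24); 3, 6 and 9 join that line as they are needed.

**Step 11 (proposed new method).** The most likely failure is loss of 18 or of vinylketene 19 before the cycloaddition:
- the benzylic alkynyl ether can shift onto the arene or shed ketene;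
- the inward allyl group of 19 can pass a hydrogen to the ketene carbon ([1,5] shift);
- closure onto a linear alkyne through a strained bicyclic transition state may be slow.

A second concern is poor facial selectivity in the final electrocyclisation.

Fallback by known chemistry, setting out from 5 and returning at 22:
- Silylate 5 (TBSOTf, 2,6-lutidine) to the silyl ether, tert-butyl(dimethyl){[(1S,2S)-2-methyl-1-(3,4,5-trimethoxyphenyl)but-3-yn-1-yl]oxy}silane F1.
- Carry F1 through the conditions of steps 4 to 7: the dichlorocyclobutenone F2, the allyl carbinol F3, the methyl ether F4 and the silyloxy cyclobutenone F5.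
- Heat F5 with ethoxyacetylene (toluene, 80 °C), an intermolecular Danheiser-type annulation, to the 3-ethoxy dienone F6.
- Remove the silyl group (HF·pyridine) to the hydroxy dienone F7. Under mild acid its hydroxyl should displace ethanol at C7a (vinylogous transetherification) to give 22 together with its C5 epimer, (2S,3S,5S)-5-methoxy-3-methyl-5-(prop-2-en-1-yl)-2-(3,4,5-trimethoxyphenyl)-3,5-dihydro-1-benzofuran-6(2H)-one F8, which is removed by chromatography.

This sequence has no alkynyl ether in the substrate, needs no reduction/oxidation bracket and is no longer than the main line from 5. It gives up only the intramolecular delivery.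

**Step 7.** The ionisation that starts the hydrolysis puts positive charge next to C5. A 1,2-shift of the allyl group, or capture of water at the far end of the allyl cation, could divert material.

Fallback, setting out from 11 and returning at 14: unveil the second carbonyl before C5 becomes quaternary.
- Hydrolyse 11 with AgNO3 in warm aqueous acetone to the cyclobutenedione, 3-[(1S,2S)-1-{[(E)-1,2-dichloroethenyl]oxy}-1-(3,4,5-trimethoxyphenyl)propan-2-yl]cyclobut-3-ene-1,2-dione F9.
- Add CH2=CHCH2MgBr at −78 °C to the carbonyl remote from the branched side chain (steric preference; any regioisomer is removed) to give the hydroxy cyclobutenone, 2-[(1S,2S)-1-{[(E)-1,2-dichloroethenyl]oxy}-1-(3,4,5-trimethoxyphenyl)propan-2-yl]-4-hydroxy-4-(prop-2-en-1-yl)cyclobut-2-en-1-one F10.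
- Methylate F10 with MeI and Ag2O, the standard treatment of 4-hydroxycyclobutenones, to reach 14.

**Step 9.** With excess n-BuLi present, alkoxide-driven opening of the lithium cyclobutenoxide, or lithiation at the benzylic C2–H followed by Wittig rearrangement, could consume material.

Fallback, setting out from 15 and returning at 17:
- Silylate the carbinol (TBSOTf, 2,6-lutidine) to the silyl ether, tert-butyl({2-[(1S,2S)-1-{[(E)-1,2-dichloroethenyl]oxy}-1-(3,4,5-trimethoxyphenyl)propan-2-yl]-4-methoxy-4-(prop-2-en-1-yl)cyclobut-2-en-1-yl}oxy)dimethylsilane F11.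
- Run the elimination with two equivalents of n-BuLi at −78 °C to the silylated ynol ether, tert-butyl({2-[(1S,2S)-1-(ethynyloxy)-1-(3,4,5-trimethoxyphenyl)propan-2-yl]-4-methoxy-4-(prop-2-en-1-yl)cyclobut-2-en-1-yl}oxy)dimethylsilane F12.
- Remove the silyl group with buffered TBAF at 0 °C to give 17.

**Step 13.** Exchange of the ring oxygen for methoxide at C7a (opening the dihydrofuran), a thermal [3,3] shift of the allyl group at the coupling temperature, or simple loss of bromine could each lower the return.

Fallback, setting out from 23 and returning at 24: make the C7–O bond by oxidation of a C7–B bond.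
- Miyaura borylation (B2pin2, Pd(dppf)Cl2, KOAc, dioxane, 80 °C, short heating) to the boronate, (2S,3S,5R)-5-methoxy-3-methyl-5-(prop-2-en-1-yl)-7-(4,4,5,5-tetramethyl-1,3,2-dioxaborolan-2-yl)-2-(3,4,5-trimethoxyphenyl)-3,5-dihydro-1-benzofuran-6(2H)-one F13.
- Oxidation (NaBO3·4H2O, THF–H2O, 0 °C) to the enol, (2S,3S,5R)-7-hydroxy-5-methoxy-3-methyl-5-(prop-2-en-1-yl)-2-(3,4,5-trimethoxyphenyl)-3,5-dihydro-1-benzofuran-6(2H)-one F14.
- O-Methylation (Me2SO4, K2CO3, acetone, 20 °C) to 24.

## Further compounds

```
F1 | step 11 | tert-butyl(dimethyl){[(1S,2S)-2-methyl-1-(3,4,5-trimethoxyphenyl)but-3-yn-1-yl]oxy}silane | C#C[C@H](C)[C@H](O[Si](C)(C)C(C)(C)C)c1cc(OC)c(OC)c(OC)c1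
F2 | step 11 | 3-[(1S,2S)-1-{[tert-butyl(dimethyl)silyl]oxy}-1-(3,4,5-trimethoxyphenyl)propan-2-yl]-4,4-dichlorocyclobut-2-en-1-one | O=C1C=C(C1(Cl)Cl)[C@H](C)[C@H](O[Si](C)(C)C(C)(C)C)c1cc(OC)c(OC)c(OC)c1
F3 | step 11 | 3-[(1S,2S)-1-{[tert-butyl(dimethyl)silyl]oxy}-1-(3,4,5-trimethoxyphenyl)propan-2-yl]-4,4-dichloro-1-(prop-2-en-1-yl)cyclobut-2-en-1-ol | C=CCC1(O)C=C(C1(Cl)Cl)[C@H](C)[C@H](O[Si](C)(C)C(C)(C)C)c1cc(OC)c(OC)c(OC)c1
F4 | step 11 | tert-butyl{[(1S,2S)-2-[4,4-dichloro-3-methoxy-3-(prop-2-en-1-yl)cyclobut-1-en-1-yl]-1-(3,4,5-trimethoxyphenyl)propyl]oxy}dimethylsilane | C=CCC1(OC)C=C(C1(Cl)Cl)[C@H](C)[C@H](O[Si](C)(C)C(C)(C)C)c1cc(OC)c(OC)c(OC)c1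
F5 | step 11 | 2-[(1S,2S)-1-{[tert-butyl(dimethyl)silyl]oxy}-1-(3,4,5-trimethoxyphenyl)propan-2-yl]-4-methoxy-4-(prop-2-en-1-yl)cyclobut-2-en-1-one | C=CCC1(OC)C=C(C1=O)[C@H](C)[C@H](O[Si](C)(C)C(C)(C)C)c1cc(OC)c(OC)c(OC)c1
F6 | step 11 | 4-[(1S,2S)-1-{[tert-butyl(dimethyl)silyl]oxy}-1-(3,4,5-trimethoxyphenyl)propan-2-yl]-3-ethoxy-6-methoxy-6-(prop-2-en-1-yl)cyclohexa-2,4-dien-1-one | C=CCC1(OC)C=C(C(OCC)=CC1=O)[C@H](C)[C@H](O[Si](C)(C)C(C)(C)C)c1cc(OC)c(OC)c(OC)c1
F7 | step 11 | 3-ethoxy-4-[(1S,2S)-1-hydroxy-1-(3,4,5-trimethoxyphenyl)propan-2-yl]-6-methoxy-6-(prop-2-en-1-yl)cyclohexa-2,4-dien-1-one | C=CCC1(OC)C=C(C(OCC)=CC1=O)[C@H](C)[C@H](O)c1cc(OC)c(OC)c(OC)c1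
F8 | step 11 | (2S,3S,5S)-5-methoxy-3-methyl-5-(prop-2-en-1-yl)-2-(3,4,5-trimethoxyphenyl)-3,5-dihydro-1-benzofuran-6(2H)-one | C=CC[C@]1(OC)C=C2C(=CC1=O)O[C@H](c1cc(OC)c(OC)c(OC)c1)[C@H]2C
F9 | step 7 | 3-[(1S,2S)-1-{[(E)-1,2-dichloroethenyl]oxy}-1-(3,4,5-trimethoxyphenyl)propan-2-yl]cyclobut-3-ene-1,2-dione | O=C1C=C(C1=O)[C@H](C)[C@H](O/C(Cl)=C\Cl)c1cc(OC)c(OC)c(OC)c1
F10 | step 7 | 2-[(1S,2S)-1-{[(E)-1,2-dichloroethenyl]oxy}-1-(3,4,5-trimethoxyphenyl)propan-2-yl]-4-hydroxy-4-(prop-2-en-1-yl)cyclobut-2-en-1-one | C=CCC1(O)C=C(C1=O)[C@H](C)[C@H](O/C(Cl)=C\Cl)c1cc(OC)c(OC)c(OC)c1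
F11 | step 9 | tert-butyl({2-[(1S,2S)-1-{[(E)-1,2-dichloroethenyl]oxy}-1-(3,4,5-trimethoxyphenyl)propan-2-yl]-4-methoxy-4-(prop-2-en-1-yl)cyclobut-2-en-1-yl}oxy)dimethylsilane | C=CCC1(OC)C=C(C1O[Si](C)(C)C(C)(C)C)[C@H](C)[C@H](O/C(Cl)=C\Cl)c1cc(OC)c(OC)c(OC)c1
F12 | step 9 | tert-butyl({2-[(1S,2S)-1-(ethynyloxy)-1-(3,4,5-trimethoxyphenyl)propan-2-yl]-4-methoxy-4-(prop-2-en-1-yl)cyclobut-2-en-1-yl}oxy)dimethylsilane | C=CCC1(OC)C=C(C1O[Si](C)(C)C(C)(C)C)[C@H](C)[C@H](OC#C)c1cc(OC)c(OC)c(OC)c1
F13 | step 13 | (2S,3S,5R)-5-methoxy-3-methyl-5-(prop-2-en-1-yl)-7-(4,4,5,5-tetramethyl-1,3,2-dioxaborolan-2-yl)-2-(3,4,5-trimethoxyphenyl)-3,5-dihydro-1-benzofuran-6(2H)-one | C=CC[C@@]1(OC)C=C2C(=C(B3OC(C)(C)C(C)(C)O3)C1=O)O[C@H](c1cc(OC)c(OC)c(OC)c1)[C@H]2C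
F14 | step 13 | (2S,3S,5R)-7-hydroxy-5-methoxy-3-methyl-5-(prop-2-en-1-yl)-2-(3,4,5-trimethoxyphenyl)-3,5-dihydro-1-benzofuran-6(2H)-one | C=CC[C@@]1(OC)C=C2C(=C(O)C1=O)O[C@H](c1cc(OC)c(OC)c(OC)c1)[C@H]2C
A1 | alternative 1 | 4-[(2R)-2-[2-hydroxy-3-methoxy-4-(methoxymethoxy)phenyl]propyl]-2,6-dimethoxyphenol | COc1cc(C[C@@H](C)c2ccc(OCOC)c(OC)c2O)cc(OC)c1O
A2 | alternative 1 | 4-{(2R)-2-[2-hydroxy-3-methoxy-4-(methoxymethoxy)phenyl]propylidene}-2,6-dimethoxycyclohexa-2,5-dien-1-one | COC1=CC(=C[C@@H](C)c2ccc(OCOC)c(OC)c2O)C=C(OC)C1=O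
A3 | alternative 1 | 4-[(2S,3S)-7-methoxy-6-(methoxymethoxy)-3-methyl-2,3-dihydro-1-benzofuran-2-yl]-2,6-dimethoxyphenol | COCOc1ccc2c(c1OC)O[C@H](c1cc(OC)c(O)c(OC)c1)[C@H]2C
A4 | alternative 2 | 5-[(1S,2S)-1-hydroxy-1-(3,4,5-trimethoxyphenyl)propan-2-yl]-3-methoxybenzene-1,2-diol | COc1cc(cc(O)c1O)[C@H](C)[C@H](O)c1cc(OC)c(OC)c(OC)c1
A5 | alternative 2 | 5-[(1S,2S)-1-hydroxy-1-(3,4,5-trimethoxyphenyl)propan-2-yl]-3-methoxycyclohexa-3,5-diene-1,2-dione | COC1=CC(=CC(=O)C1=O)[C@H](C)[C@H](O)c1cc(OC)c(OC)c(OC)c1
A6 | alternative 2 | (2S,3S)-7-methoxy-3-methyl-2-(3,4,5-trimethoxyphenyl)-2,3-dihydro-1-benzofuran-5,6-dione | O=C1C=C2C(=C(OC)C1=O)O[C@H](c1cc(OC)c(OC)c(OC)c1)[C@H]2C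
A7 | alternative 3 | (2R)-3-diazo-8-methoxy-7-(prop-2-en-1-yloxy)-2-(3,4,5-trimethoxyphenyl)-2,3-dihydro-4H-1-benzopyran-4-one | C=CCOc1ccc2C(=O)C(=[N+]=[N-])[C@@H](c3cc(OC)c(OC)c(OC)c3)Oc2c1OC
A8 | alternative 3 | methyl (2S,3S)-7-methoxy-6-(prop-2-en-1-yloxy)-2-(3,4,5-trimethoxyphenyl)-2,3-dihydro-1-benzofuran-3-carboxylate | C=CCOc1ccc2c(c1OC)O[C@H](c1cc(OC)c(OC)c(OC)c1)[C@H]2C(=O)OC
```
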